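At early times the two products appear in the ratio of their rates: in teal, left-handed over right-handed product is 2.78 at 0.833 min. By 4.00 min it reads 2.39, and both ratios carry the scatter of 0.5 percentage points. But left-handed substrate has gone into product faster than right-handed, so the two substrates no longer stand equal, and the plain ratio of the products is a weak link.

the same everywhere: left-handed substrate 0.056 M; right-handed substrate 0.056 M; free catalyst 0.46 mol%

| flask | coupling partner | racemization catalyst | remark | time |
|---|---|---|---|---|
| teal | 2 equiv | 3.9 mol% | run made earlier |  |
| blue | 2 equiv | 5.8 mol% | run made earlier |  |
| flask | 2.00 equiv | 7.8 mol% |  | 5.0 min |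

| run | time / min | left-handed product / % | right-handed product / % | left-handed substrate / % |
|---|---|---|---|---|
| teal | 0.333 | 3.7 | 1.3 | 46.7 |
| teal | 0.500 | 5.7 | 2.0 | 44.0 |
| teal | 0.833 | 8.9 | 3.2 | 41.6 |
| teal | 1.33 | 11.9 | 4.2 | 38.6 |
| teal | 2.50 | 18.1 | 5.8 | 32.5 |
| teal | 4.00 | 23.2 | 9.7 | 27.5 |
| blue | 0.667 | 6.9 | 1.9 | 43.3 |
| blue | 1.33 | 12.9 | 4.5 | 37.9 |
| blue | 2.00 | 15.6 | 4.8 | 34.7 |
| blue | 2.50 | 17.3 | 6.3 | 32.6 |
| blue | 3.00 | 20.1 | 8.3 | 31.1 |
| blue | 4.00 | 22.3 | 9.0 | 27.8 |

(readings scatter by 0.5 percentage points)

- free catalyst is single-handed; left-handed substrate and right-handed substrate are mirror images of each other, charged as a racemate, each of them at the stated concentration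
- an excess is the difference of the two amounts in percent of their sum
- an excess is below zero if the other one leads

- left-handed product and right-handed product together, in percent of the left-handed substrate and right-handed substrate charged together, at 5.0 min
- excess of left-handed product over right-handed product in the product at 5.0 min
- whether the exchange between left-handed substrate and right-handed substrate keeps pace with the reaction: how far the product's excess at 5.0 min gets from its value without exchange to its value with instant exchange (above 80% keeps pace, below 20% hardly takes part, else lags behind)

We reforge that link. We take both rates to carry the same factor c(coupling partner)·c(free catalyst), each times its own substrate. Dividing one rate by the other removes time, and integrating gives a closed form: the log of the left-handed substrate's remaining fraction is s times that of the right-handed one. Exchange is neglected here, and the readings allow it: left-handed substrate plus left-handed product still make half of the charge at 4.00 min in teal, and half in blue.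

Each remaining fraction is reckoned from its product. Pooling both runs at 2.50 min and 4.00 min gives, as a reading, the selectivity factor s, the summed log loss of left-handed over that of right-handed, 3.11.

The left-handed log loss is 0.437, then 0.607. It bends, so we let its reciprocal run straight in reciprocal time, a falling pseudo-first-order constant integrated. For the flask at 5.0 min this gives 0.697. That means left-handed product 25.1% and right-handed product 10.1%, so we commit to 35.2% and an excess of 42.6%. Instant exchange would hold the excess at 51.3%, and with the balance as it stands we expect exchange to hardly take part.

The forecast says 35%, 41.5% and hardly takes part, on the reading that “Little right-handed substrate therefore crosses over”. The flask gives 35.7%, 44.1% and hardly takes part, 11% of the way.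

    coupling partner ⇌ dormant form (K = 1.11, k = 0.135 min⁻¹)
    coupling partner + free catalyst + left-handed substrate → free catalyst + left-handed product (k = 8440 M⁻² min⁻¹)
    coupling partner + free catalyst + right-handed substrate → free catalyst + right-handed product (k = 2680 M⁻² min⁻¹)
    left-handed substrate + racemization catalyst ⇌ right-handed substrate + racemization catalyst, rate k4*[racemization catalyst]*[left-handed substrate] forward; the back reaction follows from the equilibrium constant (k = 15.2 M⁻¹ min⁻¹)
    coupling partner + racemization catalyst → spent catalyst B (k = 0.981 M⁻¹ min⁻¹)
    racemization catalyst → spent catalyst A (k = 0.202 min⁻¹)

In the flask, coupling partner ran down to 53.9% of its charge by 2.50 min while dormant form built up to 0.0235 M, and half of the left-handed product made up to 5.0 min was there by 1.49 min. Racemization catalyst in the flask sank to 26.4% of its charge at 5.00 min; at 1.36 min, making left-handed product used left-handed substrate at 3.8 times the forward rate of the exchange alone. Carried over, s turns the flask's 25.7% left-handed product into 10.4% right-handed, against 9.97% computed. In the neighbour flask with 0.12 mol% free catalyst, 10.0% left-handed product gives 3.48% right-handed and an excess of 48.4%; computed are 3.41% and 49.3%.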